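**Retrosynthetic overview**

1. The target is achiral: A–O–B–O–C–O–D–O–E–O–F–O–G–O–H, with ethers A1–O–B1, B4–O–C1, C2–O–D1, D4–O–E1, E2–O–F1, F4–O–G1 and G2–O–H1. The last step cleaves 18 methyl and 3 ethyl ethers.
2. Feature: ring D carries oxygen on D1, D3, D4 and D5, with the ether to ring E on D4 (a 2-aryloxyphloroglucinol). D4 with its aryloxy group is a ketene carbon, D3 the ketene carbonyl, D5–D6 an ethoxyalkyne and D1–D2 a silyloxyalkyne.
3. Key disconnection: ring D from a 4-aryloxy-3-ethoxycyclobutenone and (triisopropylsilyloxy)acetylene by benzannulation. The cyclobutenone comes from an aryloxyketene (ring E phenol plus bromoacetate) and ethoxyacetylene.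
4. The pairs B–C, D–E and F–G are the same dimer, so ring E carries iodine on E2 in place of a protected oxygen. One dimer is made once and used three times; its D1-type phenol, freed from the silyl ether, is the nucleophile in each Ullmann coupling with the hindered iodide (G2–O–H1, E2–O–F1, C2–O–D1, A1–O–B1).
5. Ring order: transient four-membered cyclobutenone, then ring D (= B = F) by 6π closure. Rings A, C, E, G and H are bought as arenes, and the chain grows from ring H to ring A.

Key step: step 7

Assumption: lithium ethynolate is taken to form from ethyl formate under the ester-to-ynolate homologation conditions established for higher esters (hydrogen as the migrating group), and the hard silyl triflate is taken to silylate it on oxygen.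

**Route**

Step 1
Reactants: 1 3,4,5-trimethoxyphenol
Product: 2 2-iodo-3,4,5-trimethoxyphenol
Conditions: NIS (1.0 equiv), MeCN, 0 °C, dark
Reagents that add atoms: N-iodosuccinimide O=C1CCC(=O)N1I
Why: Electrophilic aromatic iodination, in which the only free positions (C2 and C6) are equivalent and ortho to the hydroxyl, and one equivalent of reagent at low temperature should stop at the mono-iodide.

Step 2
Reactants: 2 2-iodo-3,4,5-trimethoxyphenol; 3 methyl bromoacetate
Product: 4 methyl 2-(2-iodo-3,4,5-trimethoxyphenoxy)acetate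
Conditions: K2CO3, acetone, reflux
Reagents that add atoms: none
Why: Williamson ether synthesis of a phenoxide with a primary α-halo ester, which fixes the future D4–O–E1 oxygen–carbon bond before ring D exists.

Step 3
Reactants: 4 methyl 2-(2-iodo-3,4,5-trimethoxyphenoxy)acetate
Product: 5 2-(2-iodo-3,4,5-trimethoxyphenoxy)acetic acid
Conditions: LiOH·H2O, THF/H2O, rt; then 1 M HCl
Reagents that add atoms: lithium hydroxide [Li+].[OH-]
Why: Saponification of a methyl ester, to which the aryl iodide and the aryl ethers are inert at room temperature.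

Step 4
Reactants: 5 2-(2-iodo-3,4,5-trimethoxyphenoxy)acetic acid
Product: 6 2-(2-iodo-3,4,5-trimethoxyphenoxy)acetyl chloride
Conditions: (COCl)2, cat. DMF, CH2Cl2, 0 °C → rt; evaporate, use crude
Reagents that add atoms: oxalyl chloride ClC(=O)C(=O)Cl
Why: Acid chloride formation through the chloroiminium species from DMF and oxalyl chloride, under neutral gas-evolving conditions that leave the iodide and ethers untouched.

Step 5
Reactants: 6 2-(2-iodo-3,4,5-trimethoxyphenoxy)acetyl chloride; 7 ethoxyacetylene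
Product: 9 3-ethoxy-4-(2-iodo-3,4,5-trimethoxyphenoxy)cyclobut-2-en-1-one (racemic), via aryloxyketene 8 (not isolated)
Conditions: Et3N (1.5 equiv), 7 (3 equiv), CH2Cl2, 0 °C → rt, slow addition of 6; Et3N-deactivated silica
Reagents that add atoms: none
Why: Dehydrochlorination gives aryloxyketene 8, which the electron-rich alkyne traps in a ketene–ynol ether (2+2) cycloaddition in which the nucleophilic unsubstituted alkyne carbon bonds to the ketene carbonyl carbon, so that the ethoxy group ends on C3 next to the aryloxy-bearing C4, while slow addition keeps ketene dimerisation down.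

Step 6
Reactants: 10 ethyl formate; 11 dibromomethane; 12 triisopropylsilyl trifluoromethanesulfonate
Product: 15 (triisopropylsilyloxy)acetylene, via lithium 2,2-dibromoethenolate 13 (not isolated), via lithium ethynolate 14 (not isolated)
Conditions: lithium 2,2,6,6-tetramethylpiperidide (LiTMP), THF, −78 °C; LiN(SiMe3)2; n-BuLi, −78 → 0 °C; then 12 (2.2 equiv), −78 °C → rt; distil
Reagents that add atoms: none
Why: Kowalski-type ester-to-ynolate homologation applied to a formate, in which LiCHBr2 adds to 10, LiN(SiMe3)2 induces loss of ethoxide to enolate 13, bromine–lithium exchange gives a carbenoid that rearranges by 1,2-hydride shift (Fritsch–Buttenberg–Wiechell type) to ynolate 14, and the hard, bulky silyl triflate silylates 14 on oxygen.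

Step 7
Reactants: 9 3-ethoxy-4-(2-iodo-3,4,5-trimethoxyphenoxy)cyclobut-2-en-1-one; 15 (triisopropylsilyloxy)acetylene
Product: 20 3-ethoxy-2-(2-iodo-3,4,5-trimethoxyphenoxy)-5-(triisopropylsilyloxy)phenol (D–E dimer phenol), via vinylketene 16 (not isolated), via 4-alkenylcyclobutenone 17 (not isolated), via dienylketene 18 (not isolated), via cyclohexa-2,4-dienone 19 (not isolated)
Conditions: 15 (2 equiv), toluene (0.2 M), 80 → 110 °C, argon, dark
Reagents that add atoms: none
Why: Heat opens cyclobutenone 9 by 4π conrotatory cleavage of its C1–C4 bond, the aryloxy group on C4 turning outward, to give vinylketene 16, in which D3 is the ketene carbon, D4 the aryloxy carbon and D5–D6 the former ethoxyalkyne carbons. The ketene adds silyloxyalkyne 15 in a polar (2+2) step that forms D2–D3 and D1–D6 and gives 4-alkenylcyclobutenone 17, whose second 4π opening delivers dienylketene 18. Ring D then closes by thermal disrotatory 6π electrocyclisation of 18, which re-forms D3–D4, and cyclohexadienone 19 tautomerises to phenol 20; the closest known reaction is the Danheiser benzannulation of cyclobutenones with trialkylsilyloxyalkynes. No stereocentre is created, since the stereocentres of 9, 17 and 19 are lost on aromatisation. The step needs the regiochemistry of the (2+2) addition, and the polarity of the partners secures it: the unsubstituted, nucleophilic alkyne carbon bonds to the electrophilic ketene carbon, so the silyloxy group ends meta to the new hydroxyl and para to the aryl ether. An excess of 15 and moderate dilution should keep the vinylketene from being trapped by product phenol or by itself.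

Step 8
Reactants: 20 3-ethoxy-2-(2-iodo-3,4,5-trimethoxyphenoxy)-5-(triisopropylsilyloxy)phenol
Product: 21 [3-ethoxy-4-(2-iodo-3,4,5-trimethoxyphenoxy)-5-methoxyphenoxy]triisopropylsilane (dimer building block)
Conditions: MeI, K2CO3, acetone, 40 °C
Reagents that add atoms: iodomethane CI
Why: Williamson methylation of the only free hydroxyl (D3–OH), with a weak base in acetone that should leave the triisopropylsilyl ether and the aryl iodide intact.

Step 9
Reactants: 21 dimer building block (here rings F–G); 1 3,4,5-trimethoxyphenol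
Product: 22 {3-ethoxy-5-methoxy-4-[3,4,5-trimethoxy-2-(3,4,5-trimethoxyphenoxy)phenoxy]phenoxy}triisopropylsilane (F–G–H trimer silyl ether)
Conditions: 1 (1.5 equiv), CuI (20 mol%), N,N-dimethylglycine hydrochloride (40 mol%), Cs2CO3, 1,4-dioxane, 105 °C
Reagents that add atoms: none
Why: Ullmann diaryl ether synthesis in which the copper–amino acid catalyst activates the G2–I bond, the only halide present, and couples it with the unhindered phenoxide of 1, while the silyl ether should tolerate carbonate in an aprotic, weakly polar solvent.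

Step 10
Reactants: 22 F–G–H trimer silyl ether
Product: 23 3-ethoxy-5-methoxy-4-[3,4,5-trimethoxy-2-(3,4,5-trimethoxyphenoxy)phenoxy]phenol (F–G–H trimer phenol)
Conditions: Bu4NF, THF, 0 °C; then dilute HCl
Reagents that add atoms: none
Why: Fluoride cleaves the Si–O bond (strong Si–F bond formed) and frees the F1 phenol, while alkyl aryl and diaryl ethers are inert.

Step 11
Reactants: 23 F–G–H trimer phenol; 21 dimer building block (here rings D–E)
Product: 24 D–E–F–G–H pentamer silyl ether (silyl ether on D1; ethers D4–O–E1, E2–O–F1, F4–O–G1, G2–O–H1; OMe on D3, F3, E3–E5, G3–G5, H3–H5; OEt on D5, F5)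
Conditions: CuI (20 mol%), N,N-dimethylglycine hydrochloride (40 mol%), Cs2CO3, 1,4-dioxane, 105 °C
Reagents that add atoms: none
Why: The same Ullmann coupling forms E2–O–F1 from the F1 phenoxide of 23, which has no ortho substituent and no halide of its own, and the E2 iodide of 21, so self-condensation of either partner is excluded.

Step 12
Reactants: 24 D–E–F–G–H pentamer silyl ether
Product: 25 D–E–F–G–H pentamer phenol (free OH on D1)
Conditions: Bu4NF, THF, 0 °C; then dilute HCl
Reagents that add atoms: none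
Why: Fluoride-induced desilylation frees the D1 phenol, the oxygen that the silyloxyalkyne brought into ring D.

Step 13
Reactants: 25 D–E–F–G–H pentamer phenol; 21 dimer building block (here rings B–C)
Product: 26 B–C–D–E–F–G–H heptamer silyl ether (silyl ether on B1; OMe on B3, D3, F3, C3–C5, E3–E5, G3–G5, H3–H5; OEt on B5, D5, F5)
Conditions: CuI (20 mol%), N,N-dimethylglycine hydrochloride (40 mol%), Cs2CO3, 1,4-dioxane, 105 °C
Reagents that add atoms: none
Why: Third use of 21 in the same Ullmann coupling, in which the D1 phenoxide of 25 displaces the C2 iodide and forms the C2–O–D1 ether.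

Step 14
Reactants: 26 B–C–D–E–F–G–H heptamer silyl ether
Product: 27 B–C–D–E–F–G–H heptamer phenol (free OH on B1)
Conditions: Bu4NF, THF, 0 °C; then dilute HCl
Reagents that add atoms: none
Why: Fluoride-induced desilylation frees the B1 phenol without touching the 18 alkyl aryl and 6 diaryl ether links.

Step 15
Reactants: 27 B–C–D–E–F–G–H heptamer phenol; 28 2-iodo-1,3,5-trimethoxybenzene
Product: 29 fully alkylated octamer (27 carrying the 2,4,6-trimethoxyphenyl ring A on the B1 oxygen; 18 OMe, 3 OEt)
Conditions: 28 (3 equiv), CuI (20 mol%), N,N-dimethylglycine hydrochloride (40 mol%), Cs2CO3, 1,4-dioxane, 105 °C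
Reagents that add atoms: none
Why: Ullmann coupling of the unhindered B1 phenoxide with the di-ortho-methoxy iodide used in excess, the classical pairing for 2,4,6-trimethoxyphenyl aryl ethers, closes the chain at A1–O–B1.

Step 16
Reactants: 29 fully alkylated octamer
Product: 30 target CNP0206369.0 (octamer A–H with 21 free hydroxyls)
Conditions: BBr3 (excess, about 3 equiv per ether), CH2Cl2, −78 °C → rt, argon; MeOH then degassed H2O; Sephadex LH-20
Reagents that add atoms: none
Why: Lewis acid-mediated dealkylation in which BBr3 complexes each alkyl aryl ether and bromide removes methyl or ethyl by SN2, whereas the diaryl ether links offer no sp3 carbon and survive, and hydrolysis of the aryl borates frees the polyphenol.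

**Compound list**

1 | 3,4,5-trimethoxyphenol | COc1cc(O)cc(OC)c1OC | starting material
2 | 2-iodo-3,4,5-trimethoxyphenol | Oc1cc(OC)c(OC)c(OC)c1I | intermediate
3 | methyl bromoacetate | COC(=O)CBr | starting material
4 | methyl 2-(2-iodo-3,4,5-trimethoxyphenoxy)acetate | COC(=O)COc1cc(OC)c(OC)c(OC)c1I | intermediate
5 | 2-(2-iodo-3,4,5-trimethoxyphenoxy)acetic acid | OC(=O)COc1cc(OC)c(OC)c(OC)c1I | intermediate
6 | 2-(2-iodo-3,4,5-trimethoxyphenoxy)acetyl chloride | ClC(=O)COc1cc(OC)c(OC)c(OC)c1I | intermediate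
7 | ethoxyacetylene | C#COCC | starting material
8 | (2-iodo-3,4,5-trimethoxyphenoxy)ketene | O=C=COc1cc(OC)c(OC)c(OC)c1I | intermediate
9 | 3-ethoxy-4-(2-iodo-3,4,5-trimethoxyphenoxy)cyclobut-2-en-1-one (racemic) | CCOC1=CC(=O)C1Oc1cc(OC)c(OC)c(OC)c1I | intermediate
10 | ethyl formate | CCOC=O | starting material
11 | dibromomethane | BrCBr | starting material
12 | triisopropylsilyl trifluoromethanesulfonate | CC(C)[Si](C(C)C)(C(C)C)OS(=O)(=O)C(F)(F)F | starting material
13 | lithium 2,2-dibromoethen-1-olate | [Li+].[O-]C=C(Br)Br | intermediate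
14 | lithium ethynolate | [Li+].[O-]C#C | intermediate
15 | (triisopropylsilyloxy)acetylene | C#CO[Si](C(C)C)(C(C)C)C(C)C | intermediate
16 | (3Z)-3-ethoxy-4-(2-iodo-3,4,5-trimethoxyphenoxy)buta-1,3-dien-1-one (aryloxy trans to C2) | O=C=C/C(OCC)=C/Oc1cc(OC)c(OC)c(OC)c1I | intermediate
17 | 4-[(Z)-1-ethoxy-2-(2-iodo-3,4,5-trimethoxyphenoxy)ethenyl]-3-(triisopropylsilyloxy)cyclobut-2-en-1-one (racemic) | O=C1C=C(O[Si](C(C)C)(C(C)C)C(C)C)C1/C(OCC)=C/Oc1cc(OC)c(OC)c(OC)c1I | intermediate
18 | (3E,5Z)-5-ethoxy-6-(2-iodo-3,4,5-trimethoxyphenoxy)-3-(triisopropylsilyloxy)hexa-1,3,5-trien-1-one | O=C=C/C(O[Si](C(C)C)(C(C)C)C(C)C)=C\C(OCC)=C\Oc1cc(OC)c(OC)c(OC)c1I | intermediate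
19 | 5-ethoxy-6-(2-iodo-3,4,5-trimethoxyphenoxy)-3-(triisopropylsilyloxy)cyclohexa-2,4-dien-1-one (racemic) | O=C1C=C(O[Si](C(C)C)(C(C)C)C(C)C)C=C(OCC)C1Oc1cc(OC)c(OC)c(OC)c1I | intermediate
20 | 3-ethoxy-2-(2-iodo-3,4,5-trimethoxyphenoxy)-5-(triisopropylsilyloxy)phenol (D–E dimer phenol) | CCOc1cc(O[Si](C(C)C)(C(C)C)C(C)C)cc(O)c1Oc1cc(OC)c(OC)c(OC)c1I | intermediate
21 | [3-ethoxy-4-(2-iodo-3,4,5-trimethoxyphenoxy)-5-methoxyphenoxy]triisopropylsilane (dimer building block) | CCOc1cc(O[Si](C(C)C)(C(C)C)C(C)C)cc(OC)c1Oc1cc(OC)c(OC)c(OC)c1I | intermediate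
22 | F–G–H trimer silyl ether | CCOc1cc(O[Si](C(C)C)(C(C)C)C(C)C)cc(OC)c1Oc1cc(OC)c(OC)c(OC)c1Oc1cc(OC)c(OC)c(OC)c1 | intermediate
23 | F–G–H trimer phenol | CCOc1cc(O)cc(OC)c1Oc1cc(OC)c(OC)c(OC)c1Oc1cc(OC)c(OC)c(OC)c1 | intermediate
24 | D–E–F–G–H pentamer silyl ether | CCOc1cc(O[Si](C(C)C)(C(C)C)C(C)C)cc(OC)c1Oc1cc(OC)c(OC)c(OC)c1Oc1cc(OCC)c(Oc2cc(OC)c(OC)c(OC)c2Oc2cc(OC)c(OC)c(OC)c2)c(OC)c1 | intermediate
25 | D–E–F–G–H pentamer phenol | CCOc1cc(O)cc(OC)c1Oc1cc(OC)c(OC)c(OC)c1Oc1cc(OCC)c(Oc2cc(OC)c(OC)c(OC)c2Oc2cc(OC)c(OC)c(OC)c2)c(OC)c1 | intermediate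
26 | B–C–D–E–F–G–H heptamer silyl ether | CCOc1cc(O[Si](C(C)C)(C(C)C)C(C)C)cc(OC)c1Oc1cc(OC)c(OC)c(OC)c1Oc1cc(OCC)c(Oc2cc(OC)c(OC)c(OC)c2Oc2cc(OCC)c(Oc3cc(OC)c(OC)c(OC)c3Oc3cc(OC)c(OC)c(OC)c3)c(OC)c2)c(OC)c1 | intermediate
27 | B–C–D–E–F–G–H heptamer phenol | CCOc1cc(O)cc(OC)c1Oc1cc(OC)c(OC)c(OC)c1Oc1cc(OCC)c(Oc2cc(OC)c(OC)c(OC)c2Oc2cc(OCC)c(Oc3cc(OC)c(OC)c(OC)c3Oc3cc(OC)c(OC)c(OC)c3)c(OC)c2)c(OC)c1 | intermediate
28 | 2-iodo-1,3,5-trimethoxybenzene | COc1cc(OC)c(I)c(OC)c1 | starting material
29 | fully alkylated octamer A–H (18 OMe, 3 OEt) | COc1cc(OC)cc(OC)c1Oc1cc(OCC)c(Oc2cc(OC)c(OC)c(OC)c2Oc2cc(OCC)c(Oc3cc(OC)c(OC)c(OC)c3Oc3cc(OCC)c(Oc4cc(OC)c(OC)c(OC)c4Oc4cc(OC)c(OC)c(OC)c4)c(OC)c3)c(OC)c2)c(OC)c1 | intermediate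
30 | CNP0206369.0 | Oc1cc(O)c(Oc2cc(O)c(Oc3cc(O)c(O)c(O)c3Oc3cc(O)c(Oc4cc(O)c(O)c(O)c4Oc4cc(O)c(Oc5cc(O)c(O)c(O)c5Oc5cc(O)c(O)c(O)c5)c(O)c4)c(O)c3)c(O)c2)c(O)c1 | target

**Step count and risk**

Total steps: 16. Longest linear sequence: 15 (steps 1–5 and 7–16, from compound 1); step 6 is a one-step side branch.

Step 7 (benzannulation). The donor-stabilised 3-ethoxycyclobutenone may open only at temperatures at which the silyloxyalkyne isomerises to the silylketene by 1,3-silyl shift. The vinylketene may also be consumed by the phenolic product (aryl ester formation) or by dimerisation before the alkyne adds, and the enol ether of 9 may hydrolyse on handling. The fallback builds the same dimer by classical arene chemistry and also makes steps 1 to 6 unnecessary. It sets out from silyl triflate 12, its arenes being bought 3-ethoxy-4-hydroxybenzaldehyde and 5-bromo-1,2,3-trimethoxybenzene, and comes back to the route at 21. Bromination of the aldehyde (Br2, AcOH) should give 3-bromo-5-ethoxy-4-hydroxybenzaldehyde F1. Copper-catalysed methoxide exchange (NaOMe, CuCl, MeOH/DMF, 110 °C) then gives 3-ethoxy-4-hydroxy-5-methoxybenzaldehyde F2. Ullmann coupling of this hindered phenol with 5-bromo-1,2,3-trimethoxybenzene (CuI, picolinic acid, K3PO4, DMSO, 100 °C) gives 3-ethoxy-5-methoxy-4-(3,4,5-trimethoxyphenoxy)benzaldehyde F3. NIS with catalytic CF3CO2H should iodinate the trimethoxyphenoxy ring ortho to the ether oxygen, the aldehyde ring being deactivated, to give 3-ethoxy-4-(2-iodo-3,4,5-trimethoxyphenoxy)-5-methoxybenzaldehyde F4. Acid-catalysed Dakin oxidation (H2O2, cat. H2SO4, MeOH) converts the formyl group into the hydroxyl of 3-ethoxy-4-(2-iodo-3,4,5-trimethoxyphenoxy)-5-methoxyphenol F5, and silylation with 12 and 2,6-lutidine gives 21.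

Step 13 (Ullmann coupling of the pentamer phenol with the hindered iodide). Copper insertion into the di-ortho-oxygenated C–I bond may be slow with a large phenoxide, so that hydrodeiodination competes. Loss of the silyl group from 21 under hot carbonate would free a phenol on the iodide partner and lead to self-condensation. The same risks apply, to a smaller degree, to steps 9, 11 and 15. The fallback reverses the polarity, so that the hindered site becomes the nucleophile in a palladium-catalysed etherification. It sets out from 21 and 25 and comes back at 26. Iodine–lithium exchange on 21 (n-BuLi, THF, −78 °C), borylation with B(OMe)3 and oxidation (H2O2, AcOH) should give 6-[2-ethoxy-6-methoxy-4-(triisopropylsilyloxy)phenoxy]-2,3,4-trimethoxyphenol F6. Phenol 25 is converted with Tf2O and pyridine into the D1 trifluoromethanesulfonate of the pentamer F7. Coupling of F6 with F7 (Pd2(dba)3, 2-di-tert-butylphosphino-2',4',6'-triisopropylbiphenyl, K3PO4, toluene, 100 °C) gives 26.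

Step 16 (cleavage of 21 alkyl ethers). Partially dealkylated aryl borates may precipitate from CH2Cl2 and stop the reaction short, and the pyrogallol-type rings C, E, G and H may oxidise in air during aqueous isolation. The fallback isolates the product as a stable derivative, sets out from 29 and comes back at 30. After BBr3 treatment the crude polyphenol is acetylated without purification (Ac2O, pyridine, DMAP) to the henicosaacetate of the octamer F8. This ester is soluble and can be chromatographed on silica, so incompletely dealkylated material can be separated and returned to BBr3. Acid methanolysis (HCl in MeOH, rt, argon) then releases 30 under non-oxidising conditions.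

**Further compounds**

F1 | step 7 | 3-bromo-5-ethoxy-4-hydroxybenzaldehyde | CCOc1cc(C=O)cc(Br)c1O
F2 | step 7 | 3-ethoxy-4-hydroxy-5-methoxybenzaldehyde | CCOc1cc(C=O)cc(OC)c1O
F3 | step 7 | 3-ethoxy-5-methoxy-4-(3,4,5-trimethoxyphenoxy)benzaldehyde | CCOc1cc(C=O)cc(OC)c1Oc1cc(OC)c(OC)c(OC)c1
F4 | step 7 | 3-ethoxy-4-(2-iodo-3,4,5-trimethoxyphenoxy)-5-methoxybenzaldehyde | CCOc1cc(C=O)cc(OC)c1Oc1cc(OC)c(OC)c(OC)c1I
F5 | step 7 | 3-ethoxy-4-(2-iodo-3,4,5-trimethoxyphenoxy)-5-methoxyphenol | CCOc1cc(O)cc(OC)c1Oc1cc(OC)c(OC)c(OC)c1I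
F6 | step 13 | 6-[2-ethoxy-6-methoxy-4-(triisopropylsilyloxy)phenoxy]-2,3,4-trimethoxyphenol | CCOc1cc(O[Si](C(C)C)(C(C)C)C(C)C)cc(OC)c1Oc1cc(OC)c(OC)c(OC)c1O
F7 | step 13 | D1 trifluoromethanesulfonate of pentamer phenol 25 | CCOc1cc(OS(=O)(=O)C(F)(F)F)cc(OC)c1Oc1cc(OC)c(OC)c(OC)c1Oc1cc(OCC)c(Oc2cc(OC)c(OC)c(OC)c2Oc2cc(OC)c(OC)c(OC)c2)c(OC)c1
F8 | step 16 | henicosaacetate of the octamer | CC(=O)Oc1cc(OC(C)=O)c(Oc2cc(OC(C)=O)c(Oc3cc(OC(C)=O)c(OC(C)=O)c(OC(C)=O)c3Oc3cc(OC(C)=O)c(Oc4cc(OC(C)=O)c(OC(C)=O)c(OC(C)=O)c4Oc4cc(OC(C)=O)c(Oc5cc(OC(C)=O)c(OC(C)=O)c(OC(C)=O)c5Oc5cc(OC(C)=O)c(OC(C)=O)c(OC(C)=O)c5)c(OC(C)=O)c4)c(OC(C)=O)c3)c(OC(C)=O)c2)c(OC(C)=O)c1
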